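## Analysis of the target

Compound 25 is a flavanone: benzo ring A is fused to dihydropyranone ring C (O1, C2, C3, C4, C4a, C8a), and aryl ring B sits on C2. Ring A carries a hydroxyl at C5 that is hydrogen-bonded to the C4 carbonyl, a prenyl group at C6 and a methoxy group at C7; ring B carries a geranyl chain at C2' and methoxy groups at C3' and C4'. The only stereocentre is C2 (S); it is benzylic, bears the ring oxygen and lies β to the ketone, so base can open ring C to a chalcone phenoxide and erase it. The three trisubstituted alkenes are sensitive to electrophilic oxidants and to acid, and acid can also add the C5 hydroxyl across the neighbouring prenyl double bond. The synthesis is hard because one isolated stereocentre must be set by a reagent that ignores three electron-rich alkenes, because acyl, oxygen and prenyl groups must be placed on adjacent carbons of ring A without isomers, and because strong acid and long basic treatments are excluded late in the route. The strategy rests on two relations in ring C. C2 carries O1 in a β position to the C4 carbonyl, so the C2–O1 bond can be made as the β C–O bond of an α,β-epoxy ketone whose α C–O bond at C3 is removed afterwards. O1 is also bound to C8a, which is ortho to the acyl-bearing C4a, so the O1–C8a bond can be closed by displacing a fluoride.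

## Retrosynthetic reasoning

**25 from 24.** The C5 hydroxyl is carried to the end as the MOM ether 24. A free phenol next to the acyl group would close ring C through the wrong oxygen at the chalcone stage and, as a phenoxide, would deaden the enone towards nucleophilic oxidation. The forward step only has to cleave an acetal that lies peri to the C4 carbonyl, which is the most labile kind of aryl MOM ether.

**24 from 22.** The O1–C8a aryl ether bond is cut, not the O1–C2 bond. Cutting at C2 would demand a substitution at the stereocentre; cutting at C8a leaves the C2–O bond untouched, so the configuration of the carbinol in 22 is that of 25. The forward reaction is an intramolecular displacement of fluoride by the alkoxide of 22, and it must outrun retro-aldol cleavage. The fluorine is ortho to the ketone and meta to both ring oxygens, so neither oxygen deactivates the carbon under attack.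

**22 from 20.** An oxygen is put back on C3, and aldol 22 becomes the product of reductive cleavage of the α C–O bond of epoxy ketone 20. This turns a difficult asymmetric acetate-type aldol of a hindered aryl methyl ketone into an asymmetric epoxidation of an enone. The forward step must break only the Cα–O bond and leave the Cβ–O bond and the ketone alone.

**20 from 18.** Both oxirane C–O bonds are cut, which leads to the E-chalcone 18. The forward reaction is a nucleophilic epoxidation under a helical D-polypeptide catalyst. It has to find one face of the enone and leave the three isolated alkenes untouched; this is the step that carries the strategy.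

**18 from 9 and 16.** The Cα=Cβ bond is cut to methyl ketone 9 and aldehyde 16. This is the convergent point: the substitution problems of ring A stay in 9 and those of ring B in 16. The forward aldol condensation has one enolisable partner and one non-enolisable partner, so cross-selectivity is built in.

**9 from 8, 6, 5, 3 and 4.** The aryl–prenyl bond at C5' (the later C6) is traced back to an O-bound 1,1-dimethylallyl group in 6, which a [3,3] shift moves to carbon and inverts to the linear prenyl group of 8 through dienone 7. Ether 6 comes from alkyne 5 by semi-hydrogenation, and 5 from phenol 3 and the tertiary propargylic chloride 4. The gain is regiocontrol: in 3 the acetyl group blocks one ortho position of the phenol, so the shift has a single free ortho carbon to go to. Phenol 8 is then capped to give 9.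

**3 from 2 and 1.** The aryl–acetyl bond is cut to the symmetrical arene 1. Its two positions between fluorine and methoxy are equivalent, so acylation poses one regiochemical question only, and it is answered by the usual preference for the less hindered carbon para to a methoxy group. In 2 only one methoxy group is ortho to the ketone, so chelation-controlled demethylation to 3 is unambiguous. An unsymmetrical phenol ether and a directed metalation would leave three competing sites.

**16 from 15, 12, 11 and 10.** The aryl–geranyl bond is cut to an aryl nucleophile and geranyl bromide 12. The bromine of 10 marks the carbon between the formyl group and the methoxy group beyond doubt. After protection as acetal 11, halogen–metal exchange gives 13, transmetalation gives 14, allylic substitution gives 15, and hydrolysis gives 16.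

## Alternatives that were turned down

**Alternative 1:** Ring A is built last by cutting C4a–C5. The precursor is the dihydropyranone A2, in which ring C and the C2 stereocentre already exist and C5 to C8 hang from the future C8a as a prenylated β-keto ester chain.
- **Forward key step:** base forms the extended enolate of the vinylogous ester, its α-carbon (the future C4a) attacks the ester carbonyl in a Claisen condensation, the ester alkoxide leaves and tautomerisation aromatises the new ring to the resorcinol A1. Methylation of the unchelated C7 hydroxyl would then give 25.
- **For:** the prenyl group sits on an sp3 carbon between two carbonyls, so ring A needs no aromatic substitution, no blocking group and no protecting group. On ring A regiochemistry this plan is stronger than the chosen one.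
- **Against:** in A2 the stereocentre is β to a ketone with the ring oxygen as leaving group, and the key step needs strong base for a slow enolate acylation, so E1cB opening of the pyranone competes directly with the wanted bond formation. A2 also requires an asymmetric hetero-Diels–Alder reaction of 16 with a diene that already carries the keto ester chain, which is long and delicate. The final methylation must distinguish two phenols.
- **Comparison:** the chosen strategy pays for ring A with a blocking acetyl group and one protecting group. In return it makes the stereocentre late and exposes it to base once, in a fast intramolecular ring closure.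

**Alternative 2:** The bonds C4a–C4, C4–C3 and O1–C2 are cut at once, which gives iodophenol A4, arylacetylene A5 and a one-carbon carbonyl unit.
- **Forward key step:** a palladium-catalysed carbonylative coupling of A4 with A5, in which an acyl-palladium species captures the alkyne and the phenol oxygen closes ring C in a 6-endo mode, gives flavone A3. C2 would then be set by enantioselective 1,4-reduction of the C2=C3 bond, followed by MOM removal.
- **For:** it is the most convergent plan; A5 comes from 16 in one homologation; A3 is flat, robust and has no stereocentre to lose; no aldol-type intermediate appears. On convergence and robustness of intermediates it is stronger than the chosen route.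
- **Against:** the stereocentre then depends on asymmetric conjugate reduction of a 2-aryl chromone. That is a β,β-disubstituted vinylogous ester, a poor hydride acceptor, hindered by the peri MOM ether and by the ortho-geranyl aryl group. Hydrogenation catalysts would not spare the three alkenes, hydride reagents risk 1,2-reduction at C4, and 5-exo closure to an aurone competes in the annulation. A4 also needs an iodination next to a prenyl group.
- **Comparison:** the chosen strategy is less convergent in ring C, but its enantio-determining step belongs to a well-studied reaction class that is chemoselective for the enone by mechanism, and it does not come last on the most valuable intermediate.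

**Alternative 3:** Ring C is cut at C3–C4 and O1–C2 as a [4+2] cycloaddition between salicylaldehyde A7 and styrene A8.
- **Forward key step:** an orthoformate and a chiral Brønsted acid turn the aldehyde carbon of A7 into an electrophilic, quinone-methide-like 4π component that adds A8, which gives the 2,4-cis 4-methoxyflavan A6. Oxidation at C4 and MOM removal would follow.
- **For:** both new bonds of ring C and the C2 stereocentre arise in one catalytic step from simple partners, and no base-sensitive intermediate occurs. In the ring-forming stage it is shorter than the chosen route.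
- **Against:** a strong acid and a benzylic cation are generated beside three nucleophilic trisubstituted alkenes, each of which can trap the cation or start a cation–olefin cyclisation of the geranyl chain. The MOM acetal is acid-labile, and its loss would let the second ortho oxygen close the isomeric ring. A8 is twisted by its ortho substituent and is a poorer 2π partner than the prenyl and geranyl alkenes. C4 emerges at the wrong oxidation level, so further redox steps on an oxidisable molecule are needed.
- **Comparison:** the chosen strategy uses only basic, nucleophilic or reductive conditions until a last mild acid step, which suits the functional groups of 25 better. It gives up the one-step ring construction for that.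

Key step: step 10

Remark on the chemistry: compounds 1, 4, 10 and 12 are assumed to be purchasable and poly-D-leucine to be made by amine-initiated polymerisation of D-leucine N-carboxyanhydride; prenyl means 3-methylbut-2-enyl, geranyl means (2E)-3,7-dimethylocta-2,6-dienyl, MOM means methoxymethyl, and primed chalcone locants belong to the benzoyl ring.

## Route

Step 1
Reactants: 1 1-fluoro-3,5-dimethoxybenzene
Product: 2 1-(2-fluoro-4,6-dimethoxyphenyl)ethanone
Conditions: AcCl, AlCl3, CH2Cl2, −10 → 0 °C
Reagents that add atoms: acetyl chloride, CC(Cl)=O
Why: Friedel–Crafts acylation; the two carbons flanked by fluorine and methoxy are equivalent, each is para to the other methoxy group and less hindered than the carbon between the two methoxy groups, so one ketone should predominate and the minor isomer can be removed by crystallisation.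

Step 2
Reactants: 2 1-(2-fluoro-4,6-dimethoxyphenyl)ethanone
Product: 3 1-(2-fluoro-6-hydroxy-4-methoxyphenyl)ethanone
Conditions: BCl3, CH2Cl2, −78 → 0 °C; aq. work-up
Reagents that add atoms: none
Why: Chelation-controlled aryl methyl ether cleavage; boron binds the ketone oxygen and the ortho methoxy oxygen in a six-membered chelate and chloride removes that methyl group only, since the para methoxy group has no such assistance.

Step 3
Reactants: 3 1-(2-fluoro-6-hydroxy-4-methoxyphenyl)ethanone; 4 3-chloro-3-methylbut-1-yne
Product: 5 1-[2-fluoro-4-methoxy-6-(2-methylbut-3-yn-2-yloxy)phenyl]ethanone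
Conditions: DBU, CuCl2·2H2O (cat.), MeCN, 0 °C → rt
Reagents that add atoms: none
Why: Copper-catalysed propargylic etherification; the copper acetylide of 4 loses chloride to an allenylidene-type electrophile that the phenoxide captures at the tertiary carbon, and DBU is strong enough to deprotonate the hydrogen-bonded phenol fully.

Step 4
Reactants: 5 1-[2-fluoro-4-methoxy-6-(2-methylbut-3-yn-2-yloxy)phenyl]ethanone
Product: 6 1-[2-fluoro-4-methoxy-6-(2-methylbut-3-en-2-yloxy)phenyl]ethanone
Conditions: H2 (1 atm), Pd/CaCO3 poisoned with Pb(OAc)2, quinoline, EtOAc, rt
Reagents that add atoms: none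
Why: Lindlar semi-hydrogenation of the terminal alkyne stops at the alkene on the poisoned catalyst, and the aryl ketone and the aryl fluoride are not reduced under these conditions.

Step 5
Reactants: 6 1-[2-fluoro-4-methoxy-6-(2-methylbut-3-en-2-yloxy)phenyl]ethanone
Product: 8 1-(2-fluoro-6-hydroxy-4-methoxy-5-prenylphenyl)ethanone, via dienone 7 (not isolated)
Conditions: PhNEt2, 130 °C
Reagents that add atoms: none
Why: Aromatic Claisen rearrangement; the [3,3] shift can reach only the one unsubstituted ortho carbon because the other bears the acetyl group, it inverts the 1,1-dimethylallyl unit into the linear prenyl group of dienone 7, and tautomerisation to phenol 8 makes it irreversible, while the basic solvent suppresses acid-catalysed chroman formation.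

Step 6
Reactants: 8 1-(2-fluoro-6-hydroxy-4-methoxy-5-prenylphenyl)ethanone
Product: 9 1-[2-fluoro-4-methoxy-6-(methoxymethoxy)-5-prenylphenyl]ethanone
Conditions: NaH, MOMCl, DMF, 0 °C → rt
Reagents that add atoms: chloromethyl methyl ether, COCCl
Why: O-alkylation of the sodium phenoxide (Williamson type); the hydride is used because the phenol is hydrogen-bonded and flanked by acetyl and prenyl groups, and one equivalent deprotonates the phenol long before the methyl ketone.

Step 7
Reactants: 10 2-bromo-3,4-dimethoxybenzaldehyde
Product: 11 2-bromo-1-(dimethoxymethyl)-3,4-dimethoxybenzene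
Conditions: HC(OMe)3, MeOH, p-TsOH·H2O (cat.), rt; Et3N quench
Reagents that add atoms: trimethyl orthoformate, COC(OC)OC; methanol, CO
Why: Acid-catalysed acetalisation driven to completion by the orthoformate as water scavenger; the acetal masks the aldehyde against butyllithium in the next step.

Step 8
Reactants: 11 2-bromo-1-(dimethoxymethyl)-3,4-dimethoxybenzene; 12 geranyl bromide
Product: 16 2-geranyl-3,4-dimethoxybenzaldehyde, via aryllithium 13 (not isolated), via arylcopper 14 (not isolated), via geranylated acetal 15 (not isolated)
Conditions: n-BuLi, THF, −78 °C; CuBr·SMe2, −78 → −40 °C; 12, −78 → 0 °C; then 1 M HCl (aq), THF, rt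
Reagents that add atoms: water, O
Why: Bromine–lithium exchange fixes the carbanion of 13 at the carbon between acetal and methoxy; transmetalation to monovalent copper in 14 makes the coupling with the primary allylic bromide an SN2 substitution (the SN2' path would build a quaternary carbon) that keeps the E double bond; brief dilute acid in the work-up hydrolyses acetal 15 to the aldehyde without touching the diene.

Step 9
Reactants: 9 1-[2-fluoro-4-methoxy-6-(methoxymethoxy)-5-prenylphenyl]ethanone; 16 2-geranyl-3,4-dimethoxybenzaldehyde
Product: 18 (E)-2'-fluoro-4'-methoxy-6'-(methoxymethoxy)-5'-prenyl-2-geranyl-3,4-dimethoxychalcone, via racemic aldol 17 (not isolated)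
Conditions: KOH, EtOH–THF, 0 °C → rt
Reagents that add atoms: none
Why: Claisen–Schmidt condensation; only ketone 9 can enolise and only aldehyde 16 can accept, and E1cB dehydration of aldol 17 gives the conjugated E-enone as the thermodynamic product.

Step 10
Reactants: 18 (E)-2'-fluoro-4'-methoxy-6'-(methoxymethoxy)-5'-prenyl-2-geranyl-3,4-dimethoxychalcone
Product: 20 (2S,3R)-2,3-epoxy-1-[2-fluoro-4-methoxy-6-(methoxymethoxy)-5-prenylphenyl]-3-(2-geranyl-3,4-dimethoxyphenyl)propan-1-one (the αS,βR trans-epoxide of 18), via hydroperoxy enolate 19 (not isolated)
Conditions: poly-D-leucine, urea·H2O2, DBU, THF, rt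
Reagents that add atoms: hydrogen peroxide (as its urea adduct), OO
Why: This is a Juliá–Colonna epoxidation, the polypeptide-catalysed asymmetric form of the Weitz–Scheffer reaction. Hydroperoxide anion, formed from the urea adduct by DBU, adds to Cβ of the enone while the enone carbonyl and the peroxide are held by the N–H groups at the amino end of the poly-leucine helix, which gives enolate 19. The enolate carbon then attacks the near peroxide oxygen and expels hydroxide, a 3-exo-tet closure that forms the Cα–O bond and the oxirane, the only ring made in this step. The new centre at Cβ (R, the later C2) is controlled by the screw sense of the helix: the D-polymer is the mirror image of the common L-polymer, which steers chalcones into the (αR,βS) series, so the (αS,βR) epoxide is expected here. The centre at Cα (S) is tied to Cβ because closure of the enolate derived from the E-enone gives the trans-oxirane. The step needs chemoselectivity for the enone over three trisubstituted alkenes, and the nucleophilic oxidant secures it because isolated electron-rich alkenes do not accept hydroperoxide anion. It also needs facial selectivity on a hindered enone; the 2,6-disubstituted benzoyl group is twisted out of the enone plane and should be accommodated like the bulky tert-alkyl ketones that are good substrates of this reaction. The fluoroarene, the MOM acetal and the ketone should survive because conjugate addition to the enone at room temperature is much faster than attack on a twisted fluoroarene.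

Step 11
Reactants: 20 (2S,3R)-2,3-epoxy-1-[2-fluoro-4-methoxy-6-(methoxymethoxy)-5-prenylphenyl]-3-(2-geranyl-3,4-dimethoxyphenyl)propan-1-one
Product: 22 (3S)-1-[2-fluoro-4-methoxy-6-(methoxymethoxy)-5-prenylphenyl]-3-(2-geranyl-3,4-dimethoxyphenyl)-3-hydroxypropan-1-one, via samarium enolate 21 (not isolated)
Conditions: SmI2 (2.2 equiv), THF–MeOH, −90 °C
Reagents that add atoms: none
Why: Reductive opening of an α,β-epoxy ketone; two single-electron transfers from divalent samarium through the ketyl break only the Cα–O bond and give enolate 21, which methanol protonates at once, while the Cβ–O bond is untouched, so the R epoxide carbon becomes the S carbinol (only the ranking of its substituents changes); the low temperature should prevent β-elimination and retro-aldol cleavage.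

Step 12
Reactants: 22 (3S)-1-[2-fluoro-4-methoxy-6-(methoxymethoxy)-5-prenylphenyl]-3-(2-geranyl-3,4-dimethoxyphenyl)-3-hydroxypropan-1-one
Product: 24 (2S)-2'-geranyl-3',4',7-trimethoxy-5-(methoxymethoxy)-6-prenylflavanone, via sodium alkoxide 23 (not isolated)
Conditions: NaH (1.05 equiv), THF–DMF, 0 °C; AcOH quench
Reagents that add atoms: none
Why: Intramolecular SNAr by addition–elimination; alkoxide 23 adds in a 6-exo-trig mode to the fluorine-bearing carbon, which is ortho to the ketone and meta to both ring oxygens, and fluoride leaves, closing ring C; the C2–O bond is not involved, so the S configuration is retained, and one equivalent of base at 0 °C limits retro-aldol cleavage and base-induced opening of the product.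

Step 13
Reactants: 24 (2S)-2'-geranyl-3',4',7-trimethoxy-5-(methoxymethoxy)-6-prenylflavanone
Product: 25 (2S)-2'-geranyl-5-hydroxy-3',4',7-trimethoxy-6-prenylflavanone
Conditions: HCl (1 M in MeOH), THF, 0 °C → rt
Reagents that add atoms: none
Why: Acid-catalysed acetal methanolysis; the MOM ether peri to the C4 carbonyl is cleaved more readily than an ordinary aryl MOM ether because the carbonyl oxygen assists and the freed phenol is held in a hydrogen bond, so dilute acid at room temperature should suffice and leave the alkenes and C2 untouched.

## Compound list

1 | 1-fluoro-3,5-dimethoxybenzene | COc1cc(F)cc(OC)c1 | starting material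
2 | 1-(2-fluoro-4,6-dimethoxyphenyl)ethanone | CC(=O)c1c(F)cc(OC)cc1OC | intermediate
3 | 1-(2-fluoro-6-hydroxy-4-methoxyphenyl)ethanone | CC(=O)c1c(F)cc(OC)cc1O | intermediate
4 | 3-chloro-3-methylbut-1-yne | CC(C)(Cl)C#C | starting material
5 | 1-[2-fluoro-4-methoxy-6-(2-methylbut-3-yn-2-yloxy)phenyl]ethanone | CC(=O)c1c(F)cc(OC)cc1OC(C)(C)C#C | intermediate
6 | 1-[2-fluoro-4-methoxy-6-(2-methylbut-3-en-2-yloxy)phenyl]ethanone | CC(=O)c1c(F)cc(OC)cc1OC(C)(C)C=C | intermediate
7 | 2-acetyl-3-fluoro-5-methoxy-6-(3-methylbut-2-enyl)cyclohexa-2,4-dien-1-one (racemic, not isolated) | CC(=O)C1=C(F)C=C(OC)C(CC=C(C)C)C1=O | intermediate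
8 | 1-[2-fluoro-6-hydroxy-4-methoxy-5-(3-methylbut-2-enyl)phenyl]ethanone | CC(=O)c1c(F)cc(OC)c(CC=C(C)C)c1O | intermediate
9 | 1-[2-fluoro-4-methoxy-6-(methoxymethoxy)-5-(3-methylbut-2-enyl)phenyl]ethanone | COCOc1c(CC=C(C)C)c(OC)cc(F)c1C(C)=O | intermediate
10 | 2-bromo-3,4-dimethoxybenzaldehyde | COc1ccc(C=O)c(Br)c1OC | starting material
11 | 2-bromo-1-(dimethoxymethyl)-3,4-dimethoxybenzene | COC(OC)c1ccc(OC)c(OC)c1Br | intermediate
12 | geranyl bromide, (2E)-1-bromo-3,7-dimethylocta-2,6-diene | CC(C)=CCC/C(C)=C/CBr | starting material
13 | [6-(dimethoxymethyl)-2,3-dimethoxyphenyl]lithium (not isolated) | COC(OC)c1ccc(OC)c(OC)c1[Li] | intermediate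
14 | [6-(dimethoxymethyl)-2,3-dimethoxyphenyl]copper, monovalent copper (not isolated) | COC(OC)c1ccc(OC)c(OC)c1[Cu] | intermediate
15 | 1-(dimethoxymethyl)-2-[(2E)-3,7-dimethylocta-2,6-dienyl]-3,4-dimethoxybenzene (not isolated) | COC(OC)c1ccc(OC)c(OC)c1C/C=C(\C)CCC=C(C)C | intermediate
16 | 2-[(2E)-3,7-dimethylocta-2,6-dienyl]-3,4-dimethoxybenzaldehyde | O=Cc1ccc(OC)c(OC)c1C/C=C(\C)CCC=C(C)C | intermediate
17 | 1-[2-fluoro-4-methoxy-6-(methoxymethoxy)-5-prenylphenyl]-3-(2-geranyl-3,4-dimethoxyphenyl)-3-hydroxypropan-1-one (racemic, not isolated) | COCOc1c(CC=C(C)C)c(OC)cc(F)c1C(=O)CC(O)c1ccc(OC)c(OC)c1C/C=C(\C)CCC=C(C)C | intermediate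
18 | (2E)-1-[2-fluoro-4-methoxy-6-(methoxymethoxy)-5-prenylphenyl]-3-(2-geranyl-3,4-dimethoxyphenyl)prop-2-en-1-one | COCOc1c(CC=C(C)C)c(OC)cc(F)c1C(=O)/C=C/c1ccc(OC)c(OC)c1C/C=C(\C)CCC=C(C)C | intermediate
19 | enolate of (3S)-1-[2-fluoro-4-methoxy-6-(methoxymethoxy)-5-prenylphenyl]-3-(2-geranyl-3,4-dimethoxyphenyl)-3-hydroperoxypropan-1-one (anion, not isolated) | COCOc1c(CC=C(C)C)c(OC)cc(F)c1C([O-])=C[C@H](OO)c1ccc(OC)c(OC)c1C/C=C(\C)CCC=C(C)C | intermediate
20 | (2S,3R)-2,3-epoxy-1-[2-fluoro-4-methoxy-6-(methoxymethoxy)-5-prenylphenyl]-3-(2-geranyl-3,4-dimethoxyphenyl)propan-1-one | COCOc1c(CC=C(C)C)c(OC)cc(F)c1C(=O)[C@H]1O[C@@H]1c1ccc(OC)c(OC)c1C/C=C(\C)CCC=C(C)C | intermediate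
21 | O-samarium enolate and samarium alkoxide of 22, both as diiodides of trivalent samarium, S at the carbinol carbon (not isolated) | COCOc1c(CC=C(C)C)c(OC)cc(F)c1C(O[Sm](I)I)=C[C@H](O[Sm](I)I)c1ccc(OC)c(OC)c1C/C=C(\C)CCC=C(C)C | intermediate
22 | (3S)-1-[2-fluoro-4-methoxy-6-(methoxymethoxy)-5-prenylphenyl]-3-(2-geranyl-3,4-dimethoxyphenyl)-3-hydroxypropan-1-one | COCOc1c(CC=C(C)C)c(OC)cc(F)c1C(=O)C[C@H](O)c1ccc(OC)c(OC)c1C/C=C(\C)CCC=C(C)C | intermediate
23 | sodium alkoxide of 22, S (not isolated) | COCOc1c(CC=C(C)C)c(OC)cc(F)c1C(=O)C[C@H]([O-])c1ccc(OC)c(OC)c1C/C=C(\C)CCC=C(C)C.[Na+] | intermediate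
24 | (2S)-2-(2-geranyl-3,4-dimethoxyphenyl)-7-methoxy-5-(methoxymethoxy)-6-prenyl-2,3-dihydro-4H-chromen-4-one | COCOc1c(CC=C(C)C)c(OC)cc2c1C(=O)C[C@@H](c1ccc(OC)c(OC)c1C/C=C(\C)CCC=C(C)C)O2 | intermediate
25 | (2S)-2-(2-geranyl-3,4-dimethoxyphenyl)-5-hydroxy-7-methoxy-6-prenyl-2,3-dihydro-4H-chromen-4-one | COc1cc2c(c(O)c1CC=C(C)C)C(=O)C[C@@H](c1ccc(OC)c(OC)c1C/C=C(\C)CCC=C(C)C)O2 | target

## Step count and least certain steps

Total step count: 13. Longest linear sequence: 11 steps (steps 1 to 6 and 9 to 13, from 1); the aldehyde branch (steps 7 and 8) joins at step 9.

**Step 10 (key step).** The most likely failure is slow conjugate addition or poor facial selectivity. The enone lies between a twisted, doubly ortho-substituted benzoyl group and an ortho-geranyl aryl group and may not fit the binding site of the helix, so that racemic background epoxidation by DBU and peroxide outside the catalyst takes over. Fallback: from 18, a copper-catalysed enantioselective conjugate borylation (CuCl, NaOt-Bu, a chiral ferrocenyl bisphosphine of the Josiphos type, B2pin2, MeOH, THF, rt) would give the (3S)-β-(pinacolboryl) ketone F1. Oxidation with NaBO3·4H2O in THF–water replaces boron by oxygen with retention and returns the route at 22, so that 20 and step 11 are bypassed. The copper–boryl species adds only to the activated alkene; the ligand enantiomer that gives S at Cβ would be fixed on the parent chalcone first.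

**Step 12.** Retro-aldol fragmentation of the alkoxide, E1cB dehydration back to the chalcone, or base-induced opening of the product to a chalcone phenoxide may compete with ring closure and erode the configuration, because every one of these processes starts from the same basic medium. Fallback: from 22, silylation (TESCl, imidazole, DMF) would give the triethylsilyl ether F2. Catalytic CsF with 18-crown-6 in DMF at rt then removes silicon, the alkoxide released next to the fluoroarene closes the ring, and the fluoride expelled carries the chain, so the route returns at 24 without stoichiometric base ever being present (fluoride-catalysed SNAr of silyl ethers with aryl fluorides).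

**Step 3.** Etherification of the hydrogen-bonded, hindered phenoxide may stay incomplete while the tertiary propargylic electrophile is consumed by elimination to the enyne. Fallback: from 3, a Tsuji–Trost O-alkylation with methyl 2-methylbut-3-en-2-yl carbonate F3 (made from 2-methylbut-3-en-2-ol and methyl chloroformate) under Pd(PPh3)4 (zerovalent palladium) in THF at 0 °C would give the 1,1-dimethylallyl ether directly. The phenoxide formed on decarboxylation attacks the more substituted end of the π-allyl complex under kinetic control. The route is rejoined at 6, and 5 and step 4 are skipped.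

**Step 9.** Hydroxide or ethoxide may displace the activated fluorine, or the alkoxide of aldol 17 may close onto the fluoroarene before it dehydrates, which would form racemic flavanone; both compete with a condensation that is slow between two hindered partners. Fallback: from 9, the lithium enolate (LiHMDS, THF, −78 °C) is added to 16 and quenched cold, so that 17 is isolated. MsCl and Et3N in CH2Cl2 at 0 °C convert it into the benzylic mesylate F4, which eliminates on addition of DBU and returns the route at 18.

**Step 13.** Acid may add the freed C5 hydroxyl across the neighbouring prenyl double bond (chroman formation) or start cyclisation of the geranyl chain before the acetal is fully cleaved. Fallback: from 8, allyl bromide and K2CO3 in acetone would give the allyl ether F5. The conditions of steps 9 to 12 would then lead through chalcone F6, epoxide F7 and aldol F8 to the 5-O-allyl flavanone F9. Pd(PPh3)4 with morpholine in THF at rt removes the allyl group under neutral conditions and returns the route at 25.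

## Further compounds

F1 | step 10 | (3S)-1-[2-fluoro-4-methoxy-6-(methoxymethoxy)-5-prenylphenyl]-3-(2-geranyl-3,4-dimethoxyphenyl)-3-(4,4,5,5-tetramethyl-1,3,2-dioxaborolan-2-yl)propan-1-one | COCOc1c(CC=C(C)C)c(OC)cc(F)c1C(=O)C[C@H](B2OC(C)(C)C(C)(C)O2)c1ccc(OC)c(OC)c1C/C=C(\C)CCC=C(C)C
F2 | step 12 | triethylsilyl ether of 22, (3S) | COCOc1c(CC=C(C)C)c(OC)cc(F)c1C(=O)C[C@H](O[Si](CC)(CC)CC)c1ccc(OC)c(OC)c1C/C=C(\C)CCC=C(C)C
F3 | step 3 | methyl 2-methylbut-3-en-2-yl carbonate | COC(=O)OC(C)(C)C=C
F4 | step 9 | methanesulfonate of racemic aldol 17 | COCOc1c(CC=C(C)C)c(OC)cc(F)c1C(=O)CC(OS(C)(=O)=O)c1ccc(OC)c(OC)c1C/C=C(\C)CCC=C(C)C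
F5 | step 13 | 1-[2-(allyloxy)-6-fluoro-4-methoxy-3-prenylphenyl]ethanone | C=CCOc1c(CC=C(C)C)c(OC)cc(F)c1C(C)=O
F6 | step 13 | (E)-6'-(allyloxy)-2'-fluoro-4'-methoxy-5'-prenyl-2-geranyl-3,4-dimethoxychalcone | C=CCOc1c(CC=C(C)C)c(OC)cc(F)c1C(=O)/C=C/c1ccc(OC)c(OC)c1C/C=C(\C)CCC=C(C)C
F7 | step 13 | (αS,βR)-epoxide of F6 | C=CCOc1c(CC=C(C)C)c(OC)cc(F)c1C(=O)[C@H]1O[C@@H]1c1ccc(OC)c(OC)c1C/C=C(\C)CCC=C(C)C
F8 | step 13 | (3S)-1-[2-(allyloxy)-6-fluoro-4-methoxy-3-prenylphenyl]-3-(2-geranyl-3,4-dimethoxyphenyl)-3-hydroxypropan-1-one | C=CCOc1c(CC=C(C)C)c(OC)cc(F)c1C(=O)C[C@H](O)c1ccc(OC)c(OC)c1C/C=C(\C)CCC=C(C)C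
F9 | step 13 | (2S)-5-(allyloxy)-2'-geranyl-3',4',7-trimethoxy-6-prenylflavanone | COc1cc2c(c(OCC=C)c1CC=C(C)C)C(=O)C[C@@H](c1ccc(OC)c(OC)c1C/C=C(\C)CCC=C(C)C)O2
A1 | alternative 1 | (2S)-5,7-dihydroxy-6-prenyl-2-(2-geranyl-3,4-dimethoxyphenyl)chroman-4-one | Oc1cc2c(c(O)c1CC=C(C)C)C(=O)C[C@@H](c1ccc(OC)c(OC)c1C/C=C(\C)CCC=C(C)C)O2
A2 | alternative 1 | methyl 4-[(2S)-2-(2-geranyl-3,4-dimethoxyphenyl)-4-oxo-3,4-dihydro-2H-pyran-6-yl]-3-oxo-2-prenylbutanoate | COC(=O)C(CC=C(C)C)C(=O)CC1=CC(=O)C[C@@H](c2ccc(OC)c(OC)c2C/C=C(\C)CCC=C(C)C)O1
A3 | alternative 2 | 7-methoxy-5-(methoxymethoxy)-6-prenyl-2-(2-geranyl-3,4-dimethoxyphenyl)chromen-4-one | COCOc1c(CC=C(C)C)c(OC)cc2oc(-c3ccc(OC)c(OC)c3C/C=C(\C)CCC=C(C)C)cc(=O)c12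
A4 | alternative 2 | 2-iodo-5-methoxy-3-(methoxymethoxy)-4-prenylphenol | COCOc1c(I)c(O)cc(OC)c1CC=C(C)C
A5 | alternative 2 | 1-ethynyl-2-geranyl-3,4-dimethoxybenzene | C#Cc1ccc(OC)c(OC)c1C/C=C(\C)CCC=C(C)C
A6 | alternative 3 | (2S)-2,4-cis-4,7-dimethoxy-5-(methoxymethoxy)-6-prenyl-2-(2-geranyl-3,4-dimethoxyphenyl)chroman | COCOc1c(CC=C(C)C)c(OC)cc2c1[C@@H](OC)C[C@@H](c1ccc(OC)c(OC)c1C/C=C(\C)CCC=C(C)C)O2
A7 | alternative 3 | 2-hydroxy-4-methoxy-6-(methoxymethoxy)-5-prenylbenzaldehyde | COCOc1c(CC=C(C)C)c(OC)cc(O)c1C=O
A8 | alternative 3 | 1-ethenyl-2-geranyl-3,4-dimethoxybenzene | C=Cc1ccc(OC)c(OC)c1C/C=C(\C)CCC=C(C)C
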